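## Retrosynthetic overview

1. Germacrane numbering is used: ring C1–C10, lactone C11/C12, exocyclic CH2 = C13, C10‑methyl = C14, C4‑CH2OH = C15. The endgame is desilylation and C8 acylation with (R)‑2‑methylbutanoic acid, so all skeletal work ends at lactone 25.
2. Key disconnection (step 14): the ring bond C6–C7 and the lactone bond C11–C12 are cut together and C12 leaves as CO2. This opens the ten‑membered carbocycle and the lactone to the acyclic (Z)‑enal/terminal allene 20.
3. Enabling feature: the lactone ring O–C6–C7–C11(=C13H2)–C12 is fused to the carbocycle at C6–C7. The unit C7–C11(=C13H2) is the imprint of a monosubstituted allene C7H=C11=C13H2 carboxylated at its central carbon. C6 is an allylic carbinol, that is a former enal carbonyl, which the Z‑C4=C5 alkene holds on the side of C3.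
4. Enal 20 comes from iodoalkene 5 (C4–C6, C15) and aldehyde 13 (C1–C3, C7–C11, C14) through a C3–C4 Nozaki–Hiyama–Kishi coupling, a Shi epoxidation (C1/C10) and a Crabbé homologation (C13).
5. Ring order: oxirane (step 10), then the ten‑membered carbocycle and the γ‑lactone together (step 14).

Key step: step 14

Assumption: 6, 7, 27, (R)‑TRIP, the D‑fructose‑derived Shi ketone and Ni(cod)2 are taken as commercial. The oxazoline–sulfonamide ligand of step 8 is an auxiliary reagent accessible in both enantiomeric forms.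

## Route

Step 1
Reactants: 1 but-2-yne-1,4-diol
Product: 2 4-[(tert-butyldimethylsilyl)oxy]but-2-yn-1-ol
Conditions: NaH (1 equiv), THF, 0 °C; TBSCl (1 equiv), 0 °C → rt
Reagents that add atoms: tert-butyldimethylsilyl chloride, CC(C)(C)[Si](C)(C)Cl
Why: O‑silylation of the symmetrical diol through its sparingly soluble monosodium alkoxide should stop at the monoether and differentiates the future O15 (silylated) from O6 (free).

Step 2
Reactants: 2 4-[(tert-butyldimethylsilyl)oxy]but-2-yn-1-ol
Product: 4 (Z)-4-[(tert-butyldimethylsilyl)oxy]-3-iodobut-2-en-1-ol, via cyclic alkenylaluminate 3 (not isolated)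
Conditions: Red-Al, THF, 0 °C → rt; then I2, −78 → 0 °C
Reagents that add atoms: iodine, II
Why: Hydroxyl‑directed trans‑hydroalumination of the propargylic alcohol puts aluminium on the distal alkyne carbon inside a five‑membered aluminate, and iodinolysis with retention should give only the Z‑iodide, in which iodine (the later C3 site) is cis to the CH2OH carbon (C6).

Step 3
Reactants: 4 (Z)-4-[(tert-butyldimethylsilyl)oxy]-3-iodobut-2-en-1-ol
Product: 5 (Z)-4-[(tert-butyldimethylsilyl)oxy]-3-iodobut-2-en-1-yl acetate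
Conditions: Ac2O, pyridine, DMAP (cat.), CH2Cl2, 0 °C
Reagents that add atoms: acetic anhydride, CC(=O)OC(C)=O
Why: Standard O‑acetylation masks O6 with a group that deactivates the C4=C5 alkene towards the later epoxidation and leaves together with the alkynyl silane in step 11.

Step 4
Reactants: 6 3-(trimethylsilyl)prop-2-ynal; 7 allenylboronic acid pinacol ester
Product: 8 (3R)-1-(trimethylsilyl)hexa-1,5-diyn-3-ol
Conditions: (R)-TRIP (10 mol %), 4 Å MS, toluene, −20 °C
Reagents that add atoms: none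
Why: Chiral‑phosphoric‑acid‑catalysed asymmetric propargylation (SE2′ allenylboration through a closed chair) is expected to attack the Re face of the ynal, as with aryl and alkenyl aldehydes, which sets C8 as R and delivers two differentiated alkynes (the antipodal catalyst is equally available).

Step 5
Reactants: 8 (3R)-1-(trimethylsilyl)hexa-1,5-diyn-3-ol
Product: 9 (3R)-3-[(triethylsilyl)oxy]-1-(trimethylsilyl)hexa-1,5-diyne
Conditions: TESCl, imidazole, CH2Cl2, 0 °C
Reagents that add atoms: triethylsilyl chloride, CC[Si](Cl)(CC)CC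
Why: O‑silylation gives a C8 ether that is a poor leaving group in the nickel step and can later be removed selectively beside TBS ethers.

Step 6
Reactants: 9 (3R)-3-[(triethylsilyl)oxy]-1-(trimethylsilyl)hexa-1,5-diyne
Product: 12 (3E,6R)-4-methyl-6-[(triethylsilyl)oxy]-8-(trimethylsilyl)oct-3-en-7-yn-1-ol, via alkenylalane 10 (not isolated), via lithium alanate 11 (not isolated)
Conditions: Me3Al, Cp2ZrCl2 (cat.), CH2Cl2, 0 °C → rt; concentrate; n-BuLi, hexane–THF, −78 °C; oxirane, −78 °C → rt
Reagents that add atoms: trimethylaluminium, C[Al](C)C; oxirane, C1CO1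
Why: Zirconium‑catalysed Negishi carboalumination adds CH3 (C14) and Al syn to the terminal alkyne only (the silyl‑capped alkyne is inert), which fixes the E‑C1=C10 geometry, and the alanate opens oxirane to add C2–C3.

Step 7
Reactants: 12 (3E,6R)-4-methyl-6-[(triethylsilyl)oxy]-8-(trimethylsilyl)oct-3-en-7-yn-1-ol
Product: 13 (3E,6R)-4-methyl-6-[(triethylsilyl)oxy]-8-(trimethylsilyl)oct-3-en-7-ynal
Conditions: Dess–Martin periodinane, CH2Cl2, 0 °C → rt; used directly
Reagents that add atoms: none
Why: Dess–Martin oxidation runs without base, so the β,γ‑unsaturated aldehyde should not slip into conjugation.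

Step 8
Reactants: 5 (Z)-4-[(tert-butyldimethylsilyl)oxy]-3-iodobut-2-en-1-yl acetate; 13 (3E,6R)-4-methyl-6-[(triethylsilyl)oxy]-8-(trimethylsilyl)oct-3-en-7-ynal
Product: 14 (2Z,4S,6E,9R)-3-{[(tert-butyldimethylsilyl)oxy]methyl}-4-hydroxy-7-methyl-9-[(triethylsilyl)oxy]-11-(trimethylsilyl)undeca-2,6-dien-10-yn-1-yl acetate
Conditions: CrCl2 (3 equiv), NiCl2 (2 mol %), chiral oxazoline–sulfonamide ligand (3.3 equiv), Et3N, THF, rt
Reagents that add atoms: none
Why: The asymmetric Nozaki–Hiyama–Kishi alkenylation forms C3–C4 with retention of the Z geometry, tolerates acetate, silyl ethers and the alkyne, and the chromium‑bound ligand (enantiomer chosen for Re‑face attack on 13) sets C3 as S.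

Step 9
Reactants: 14 (2Z,4S,6E,9R)-allylic alcohol
Product: 15 (2Z,4S,6E,9R)-4-[(tert-butyldimethylsilyl)oxy]-3-{[(tert-butyldimethylsilyl)oxy]methyl}-7-methyl-9-[(triethylsilyl)oxy]-11-(trimethylsilyl)undeca-2,6-dien-10-yn-1-yl acetate
Conditions: TBSOTf, 2,6-lutidine, CH2Cl2, −78 °C
Reagents that add atoms: tert-butyldimethylsilyl triflate, CC(C)(C)[Si](C)(C)OS(=O)(=O)C(F)(F)F
Why: Silylation of O3 prevents lactol and furan formation once the cis‑disposed C6 becomes an aldehyde.

Step 10
Reactants: 15 (2Z,4S,6E,9R)-tetrasilylated dienyne acetate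
Product: 16 (2Z,4S,6R,7R,9R)-4-[(tert-butyldimethylsilyl)oxy]-3-{[(tert-butyldimethylsilyl)oxy]methyl}-6,7-epoxy-7-methyl-9-[(triethylsilyl)oxy]-11-(trimethylsilyl)undec-2-en-10-yn-1-yl acetate
Conditions: D-fructose-derived Shi ketone (30 mol %), Oxone, K2CO3, Bu4NHSO4 (cat.), borate/EDTA buffer, MeCN–DMM–H2O, 0 °C
Reagents that add atoms: potassium peroxymonosulfate (active part of Oxone), [K+].[O-]S(=O)(=O)OO
Why: In the Shi asymmetric epoxidation the D‑series dioxirane converts E‑trisubstituted alkenes through the spiro transition state into the (R,R)‑epoxide (C1 R, C10 R), while the C4=C5 alkene is deactivated by three allylic C–O bonds and shielded by silyl groups and the alkyne is inert.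

Step 11
Reactants: 16 (2Z,4S,6R,7R,9R)-epoxy acetate
Product: 17 (2Z,4S,6R,7R,9R)-4-[(tert-butyldimethylsilyl)oxy]-3-{[(tert-butyldimethylsilyl)oxy]methyl}-6,7-epoxy-7-methyl-9-[(triethylsilyl)oxy]undec-2-en-10-yn-1-ol
Conditions: K2CO3 (cat.), MeOH, 0 °C → rt
Reagents that add atoms: none
Why: Mild methanolysis effects transesterification of the acetate and protiodesilylation of the alkynyl silane in one operation and should leave the O‑silyl ethers and the epoxide untouched.

Step 12
Reactants: 17 (2Z,4S,6R,7R,9R)-epoxy alkynol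
Product: 19 (2Z,4S,6R,7R,9R)-4-[(tert-butyldimethylsilyl)oxy]-3-{[(tert-butyldimethylsilyl)oxy]methyl}-6,7-epoxy-7-methyl-9-[(triethylsilyl)oxy]dodeca-2,10,11-trien-1-ol, via propargylic amine 18 (not isolated)
Conditions: CuI (0.5 equiv), Cy2NH, (CH2O)n, 1,4-dioxane, reflux
Reagents that add atoms: formaldehyde (as paraformaldehyde), C=O
Why: The Crabbé homologation (copper‑mediated Mannich reaction, then 1,5‑hydride transfer and fragmentation) turns the terminal alkyne into the terminal allene, adds C13 and does not touch the C8 stereocentre.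

Step 13
Reactants: 19 (2Z,4S,6R,7R,9R)-allenyl allylic alcohol
Product: 20 (2Z,4S,6R,7R,9R)-4-[(tert-butyldimethylsilyl)oxy]-3-{[(tert-butyldimethylsilyl)oxy]methyl}-6,7-epoxy-7-methyl-9-[(triethylsilyl)oxy]dodeca-2,10,11-trienal
Conditions: activated MnO2, CH2Cl2, rt
Reagents that add atoms: none
Why: Neutral MnO2 oxidation is selective for the allylic alcohol and should keep the Z geometry, the allene and the epoxide.

Step 14
Reactants: 20 (2Z,4S,6R,7R,9R)-allenyl enal; 21 carbon dioxide
Product: 25 (4Z)-1β,10α-epoxy-3β,15-bis[(tert-butyldimethylsilyl)oxy]-8β-[(triethylsilyl)oxy]germacra-4,11(13)-dien-12,6α-olide, via nickelalactone 22 (not isolated), via nickel alkoxide carboxylate chelate 23 (not isolated), via hydroxy acid 24 (not isolated)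
Conditions: Ni(cod)2 (1.5 equiv), DBU (4 equiv), CO2 (1 atm), THF, 0 °C; 20 added by syringe pump (final 2 mM), then rt; cold 0.5 M HCl to pH 3, EtOAc
Reagents that add atoms: none
Why: Proposed new method: Ni(0)/DBU couples the terminal allene of 20 oxidatively with CO2, which bonds the CO2 carbon (C12) to the central allene carbon C11 and gives the 2‑carboxylato‑allylnickel(II) species 22, whose σ‑form holds nickel on the unsubstituted C13H2 end and adds through its γ‑carbon C7 to the tethered aldehyde carbon C6 to give chelate 23; acidification frees hydroxy acid 24, which should lactonise spontaneously as germacranolide hydroxy acids do. The closest known reaction type is the nickel(0)‑mediated sequential three‑component coupling of terminal allenes, CO2 and aryl aldehydes to α‑methylene‑γ‑hydroxy acids, and the ring closure resembles the chromium‑ or zinc‑mediated macrocyclisations of 2‑(alkoxycarbonyl)allyl halides onto enals that give ten‑membered germacranolide rings; new are the intramolecular ten‑membered version and an enal that is present from the start. The carbocycle closes by 10‑exo‑trig addition of the allyl γ‑carbon to C=O (SE2′ with respect to nickel), and the lactone closes by 5‑exo‑trig attack of O6 on the carboxyl carbon C12. For C6 and C7, rapid π–σ–π equilibration should funnel both allyl geometries into the less hindered syn‑π‑allyl/E‑σ‑allyl form, whose closed six‑membered chair with C5 and C8 equatorial gives the anti adduct, that is the trans‑lactone (H‑6β/H‑7α). The face of C7 is controlled by the adjacent C8 stereocentre, with H‑8 turned inside against the carboxylate‑bearing C11 (A1,3 strain), the electron‑withdrawing C–OTES bond kept out of the position anti to the forming bond and C9 anti, so that C6 should bond to the face that places C11 and O8 cis (both β). The step needs CO2 uptake before aldehyde attack (a CO2‑saturated solution against the low effective molarity of the slowly added tethered enal), C7 rather than C13 attack (nickel rests on the CH2 end), 1,2‑addition without α‑enolisation (β,β‑disubstituted enal), no ionisation or β‑elimination at C8 (silyl ether instead of the ester) and cyclisation over oligomerisation (the Z‑C4=C5 alkene and the trans‑epoxide act as two rigid turn elements).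

Step 15
Reactants: 25 protected germacranolide
Product: 26 (4Z)-1β,10α-epoxy-3β,15-bis[(tert-butyldimethylsilyl)oxy]-8β-hydroxygermacra-4,11(13)-dien-12,6α-olide
Conditions: PPTS (cat.), MeOH–CH2Cl2, 0 °C
Reagents that add atoms: none
Why: Acid‑catalysed methanolysis discriminates the far more labile TES ether from the two TBS ethers, and the weak acid should spare the epoxide.

Step 16
Reactants: 26 8β-alcohol; 27 (R)-2-methylbutanoic acid
Product: 28 (4Z)-1β,10α-epoxy-3β,15-bis[(tert-butyldimethylsilyl)oxy]-8β-[(2R)-2-methylbutanoyloxy]germacra-4,11(13)-dien-12,6α-olide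
Conditions: DCC, DMAP (cat.), CH2Cl2, 0 °C → rt
Reagents that add atoms: none
Why: Steglich esterification acylates the only free hydroxyl with retention at C8 and, without a ketene pathway, should keep the α‑stereocentre brought in by 27.

Step 17
Reactants: 28 bis-TBS ester
Product: 29 target CNP0267576.1
Conditions: Et3N·3HF, MeCN, rt
Reagents that add atoms: none
Why: Near‑neutral fluoride desilylation frees O3 and O15 and should leave the epoxide, the ester and the α‑methylene lactone intact.

## Compound list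

1 | but-2-yne-1,4-diol | OCC#CCO | starting material
2 | 4-[(tert-butyldimethylsilyl)oxy]but-2-yn-1-ol | CC(C)(C)[Si](C)(C)OCC#CCO | intermediate
3 | sodium cyclic alkenylaluminate (five-membered Al–O–C6–C5=C4 ring) | COCCO[Al-]1(OCCOC)OCC=C1CO[Si](C)(C)C(C)(C)C.[Na+] | intermediate
4 | (Z)-4-[(tert-butyldimethylsilyl)oxy]-3-iodobut-2-en-1-ol | OC/C=C(/CO[Si](C)(C)C(C)(C)C)I | intermediate
5 | (Z)-4-[(tert-butyldimethylsilyl)oxy]-3-iodobut-2-en-1-yl acetate | CC(=O)OC/C=C(/CO[Si](C)(C)C(C)(C)C)I | intermediate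
6 | 3-(trimethylsilyl)prop-2-ynal | C[Si](C)(C)C#CC=O | starting material
7 | allenylboronic acid pinacol ester | C=C=CB1OC(C)(C)C(C)(C)O1 | starting material
8 | (3R)-1-(trimethylsilyl)hexa-1,5-diyn-3-ol | C#CC[C@@H](O)C#C[Si](C)(C)C | intermediate
9 | (3R)-3-[(triethylsilyl)oxy]-1-(trimethylsilyl)hexa-1,5-diyne | C#CC[C@@H](O[Si](CC)(CC)CC)C#C[Si](C)(C)C | intermediate
10 | (E)-alkenyldimethylalane from 9 | C[Al](C)/C=C(\C)C[C@@H](O[Si](CC)(CC)CC)C#C[Si](C)(C)C | intermediate
11 | lithium (E)-alkenyl(butyl)dimethylalanate | [Li+].CCCC[Al-](C)(C)/C=C(\C)C[C@@H](O[Si](CC)(CC)CC)C#C[Si](C)(C)C | intermediate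
12 | (3E,6R)-4-methyl-6-[(triethylsilyl)oxy]-8-(trimethylsilyl)oct-3-en-7-yn-1-ol | OCC/C=C(\C)C[C@@H](O[Si](CC)(CC)CC)C#C[Si](C)(C)C | intermediate
13 | (3E,6R)-4-methyl-6-[(triethylsilyl)oxy]-8-(trimethylsilyl)oct-3-en-7-ynal | O=CC/C=C(\C)C[C@@H](O[Si](CC)(CC)CC)C#C[Si](C)(C)C | intermediate
14 | (2Z,4S,6E,9R)-3-(TBSO-methyl)-4-hydroxy-7-methyl-9-(TESO)-11-(TMS)undeca-2,6-dien-10-yn-1-yl acetate | CC(=O)OC/C=C(/CO[Si](C)(C)C(C)(C)C)[C@@H](O)C/C=C(\C)C[C@@H](O[Si](CC)(CC)CC)C#C[Si](C)(C)C | intermediate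
15 | 4-O-TBS ether of 14 | CC(=O)OC/C=C(/CO[Si](C)(C)C(C)(C)C)[C@@H](O[Si](C)(C)C(C)(C)C)C/C=C(\C)C[C@@H](O[Si](CC)(CC)CC)C#C[Si](C)(C)C | intermediate
16 | (6R,7R)-epoxide of 15 | CC(=O)OC/C=C(/CO[Si](C)(C)C(C)(C)C)[C@@H](O[Si](C)(C)C(C)(C)C)C[C@H]1O[C@]1(C)C[C@@H](O[Si](CC)(CC)CC)C#C[Si](C)(C)C | intermediate
17 | (2Z,4S,6R,7R,9R)-epoxy alkynol (free O6–H, terminal alkyne) | OC/C=C(/CO[Si](C)(C)C(C)(C)C)[C@@H](O[Si](C)(C)C(C)(C)C)C[C@H]1O[C@]1(C)C[C@@H](O[Si](CC)(CC)CC)C#C | intermediate
18 | 12-(dicyclohexylamino) propargylic amine from 17 | OC/C=C(/CO[Si](C)(C)C(C)(C)C)[C@@H](O[Si](C)(C)C(C)(C)C)C[C@H]1O[C@]1(C)C[C@@H](O[Si](CC)(CC)CC)C#CCN(C1CCCCC1)C1CCCCC1 | intermediate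
19 | (2Z,4S,6R,7R,9R)-epoxy allenyl allylic alcohol | OC/C=C(/CO[Si](C)(C)C(C)(C)C)[C@@H](O[Si](C)(C)C(C)(C)C)C[C@H]1O[C@]1(C)C[C@@H](O[Si](CC)(CC)CC)C=C=C | intermediate
20 | (2Z,4S,6R,7R,9R)-epoxy allenyl enal | O=C/C=C(/CO[Si](C)(C)C(C)(C)C)[C@@H](O[Si](C)(C)C(C)(C)C)C[C@H]1O[C@]1(C)C[C@@H](O[Si](CC)(CC)CC)C=C=C | intermediate
21 | carbon dioxide | O=C=O | starting material
22 | nickelalactone, drawn as σ-allyl form (Ni on C13, DBU ligands omitted) | O=C/C=C(/CO[Si](C)(C)C(C)(C)C)[C@@H](O[Si](C)(C)C(C)(C)C)C[C@H]1O[C@]1(C)C[C@@H](O[Si](CC)(CC)CC)/C=C1/C[Ni]OC1=O | intermediate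
23 | macrocyclic nickel(II) 6-alkoxide 12-carboxylate chelate (DBU ligands omitted) | C=C1C(=O)O[Ni]O[C@@H]2/C=C(/CO[Si](C)(C)C(C)(C)C)[C@@H](O[Si](C)(C)C(C)(C)C)C[C@H]3O[C@]3(C)C[C@@H](O[Si](CC)(CC)CC)[C@@H]12 | intermediate
24 | (4Z)-1β,10α-epoxy-6α-hydroxy-3β,15-bis(TBSO)-8β-(TESO)germacra-4,11(13)-dien-12-oic acid | C=C(C(=O)O)[C@H]1[C@H](O)/C=C(/CO[Si](C)(C)C(C)(C)C)[C@@H](O[Si](C)(C)C(C)(C)C)C[C@H]2O[C@]2(C)C[C@H]1O[Si](CC)(CC)CC | intermediate
25 | (4Z)-1β,10α-epoxy-3β,15-bis(TBSO)-8β-(TESO)germacra-4,11(13)-dien-12,6α-olide (trans-lactone, H-6β/H-7α) | C=C1C(=O)O[C@@H]2/C=C(/CO[Si](C)(C)C(C)(C)C)[C@@H](O[Si](C)(C)C(C)(C)C)C[C@H]3O[C@]3(C)C[C@@H](O[Si](CC)(CC)CC)[C@@H]12 | intermediate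
26 | 8β-hydroxy analogue of 25 | C=C1C(=O)O[C@@H]2/C=C(/CO[Si](C)(C)C(C)(C)C)[C@@H](O[Si](C)(C)C(C)(C)C)C[C@H]3O[C@]3(C)C[C@@H](O)[C@@H]12 | intermediate
27 | (R)-2-methylbutanoic acid | CC[C@@H](C)C(=O)O | starting material
28 | 8β-[(2R)-2-methylbutanoyloxy] bis-TBS ether | C=C1C(=O)O[C@@H]2/C=C(/CO[Si](C)(C)C(C)(C)C)[C@@H](O[Si](C)(C)C(C)(C)C)C[C@H]3O[C@]3(C)C[C@@H](OC(=O)[C@H](C)CC)[C@@H]12 | intermediate
29 | (1R,3S,4Z,6R,7R,8R,10R)-1,10-epoxy-3,15-dihydroxy-8-[(2R)-2-methylbutanoyloxy]germacra-4,11(13)-dien-12,6-olide | C=C1C(=O)O[C@@H]2/C=C(/CO)[C@@H](O)C[C@H]3O[C@]3(C)C[C@@H](OC(=O)[C@H](C)CC)[C@@H]12 | target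

## Step count

Total step count: 17. Longest linear sequence: 14 steps (steps 4–17, from 6 and 7).

## Steps most likely to fail

1. **Step 14.**
 - What may go wrong:
   - The allylnickel–aldehyde addition may be too slow at high dilution, so that oligomerisation or protonation wins.
   - DBU may isomerise the Z‑enal.
   - The enal may sequester Ni(0).
   - Control of the C7 face by C8 may be weak.
 - Fallback (known chemistry, the two bonds made in separate operations): it sets out from 17 and comes back at 25. The primary alcohol of 17 is silylated (TESCl, imidazole) to the bis‑TES ether F1. Alkyne deprotonation (n‑BuLi, −78 °C) and methyl chloroformate give the ynoate F2, which holds the C11–C12 bond. Reductive hydroxymethylation (DIBAL‑H/NMO, then formaldehyde; vinylalumination) gives the hydroxymethyl enoate F3, and acetylation gives the allylic acetate F4. Swern oxidation, which converts only the primary allylic TES ether, gives the enal F5. Palladium‑catalysed, diethylzinc‑driven umpolung allylation at high dilution then closes C6–C7, and lactonisation onto the methyl ester in the same flask gives 25.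

2. **Step 8.**
 - What may go wrong: the ligand may give poor facial selectivity with the hindered, trisubstituted iodoalkene, and coupling may be slow.
 - Fallback: it sets out from 5 and 13 and comes back at 14. Ligand‑free Nozaki–Hiyama–Kishi coupling gives 14 together with its C3 epimer F6. Dess–Martin oxidation of the mixture gives the enone F7. Corey–Bakshi–Shibata reduction with (R)‑Me‑CBS and catecholborane (alkenyl group large, CH2 small) should return the 3S alcohol 14, so C3 is set by reagent‑controlled hydride delivery instead of by the C–C coupling.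

3. **Step 4.**
 - What may go wrong: uncatalysed background addition to the very electrophilic ynal and the small, linear alkynyl group may erode the enantioselectivity.
 - Fallback: it sets out from 6 and comes back at 8. A zinc Barbier reaction with propargyl bromide gives the racemic alcohol F8. Lipase‑catalysed acetylation with vinyl acetate (kinetic resolution) converts the R enantiomer into the acetate F9 and leaves the S alcohol F10. DIBAL‑H at −78 °C cleaves F9 to 8 without touching the C–Si bond.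

## Further compounds

F1 | step 14 | O6-TES ether of 17 | CC[Si](CC)(CC)OC/C=C(/CO[Si](C)(C)C(C)(C)C)[C@@H](O[Si](C)(C)C(C)(C)C)C[C@H]1O[C@]1(C)C[C@@H](O[Si](CC)(CC)CC)C#C
F2 | step 14 | methyl ynoate from F1 | CC[Si](CC)(CC)OC/C=C(/CO[Si](C)(C)C(C)(C)C)[C@@H](O[Si](C)(C)C(C)(C)C)C[C@H]1O[C@]1(C)C[C@@H](O[Si](CC)(CC)CC)C#CC(=O)OC
F3 | step 14 | methyl (Z)-2-(hydroxymethyl)enoate from F2 | CC[Si](CC)(CC)OC/C=C(/CO[Si](C)(C)C(C)(C)C)[C@@H](O[Si](C)(C)C(C)(C)C)C[C@H]1O[C@]1(C)C[C@@H](O[Si](CC)(CC)CC)/C=C(/CO)C(=O)OC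
F4 | step 14 | allylic acetate of F3 | CC[Si](CC)(CC)OC/C=C(/CO[Si](C)(C)C(C)(C)C)[C@@H](O[Si](C)(C)C(C)(C)C)C[C@H]1O[C@]1(C)C[C@@H](O[Si](CC)(CC)CC)/C=C(/COC(C)=O)C(=O)OC
F5 | step 14 | (Z)-enal with 2-(acetoxymethyl)enoate terminus | O=C/C=C(/CO[Si](C)(C)C(C)(C)C)[C@@H](O[Si](C)(C)C(C)(C)C)C[C@H]1O[C@]1(C)C[C@@H](O[Si](CC)(CC)CC)/C=C(/COC(C)=O)C(=O)OC
F6 | step 8 | (4R)-epimer of 14 | CC(=O)OC/C=C(/CO[Si](C)(C)C(C)(C)C)[C@H](O)C/C=C(\C)C[C@@H](O[Si](CC)(CC)CC)C#C[Si](C)(C)C
F7 | step 8 | 4-oxo enone from 14/F6 | CC(=O)OC/C=C(/CO[Si](C)(C)C(C)(C)C)C(=O)C/C=C(\C)C[C@@H](O[Si](CC)(CC)CC)C#C[Si](C)(C)C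
F8 | step 4 | racemic 1-(trimethylsilyl)hexa-1,5-diyn-3-ol | C#CCC(O)C#C[Si](C)(C)C
F9 | step 4 | (3R)-1-(trimethylsilyl)hexa-1,5-diyn-3-yl acetate | C#CC[C@@H](OC(C)=O)C#C[Si](C)(C)C
F10 | step 4 | (3S)-1-(trimethylsilyl)hexa-1,5-diyn-3-ol | C#CC[C@H](O)C#C[Si](C)(C)C
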